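The constants used here were drawn at random within sensible limits; no experiment stands behind them.

Take the nucleophile as the thing to follow, and hold the electrophile still while you do.

- eta: solid electrophile 0.16 M; nucleophile 0.160 M; time 1.0 min
- gamma: solid electrophile 0.16 M; nucleophile 0.320 M; time 1.0 min

    electrophile + nucleophile → acid set free + product (k1 = 0.37 L mol⁻¹ s⁻¹)
    nucleophile + acid set free ⇌ protonated nucleophile, settled at all times (K2 = 88 L mol⁻¹)
    2 nucleophile → homo dimer (k3 = 0.21 L mol⁻¹ s⁻¹)
    solid electrophile ⇌ electrophile, rate k4*(cs4 - [electrophile]) while solid is left; crystals form when [electrophile] > cs4 (cs4 = 41 mM, k4 = 0.93 s⁻¹)

1. part of the solid electrophile that has reacted (what has only dissolved counts as not reacted) at the end, eta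
2. part of the solid electrophile that has reacted (what has only dissolved counts as not reacted) at the end, gamma
3. what raising the concentration of nucleophile from its lowest to its highest value here does to the part of the solid electrophile that has reacted (what has only dissolved counts as not reacted) (changes below 5 percentage points count as none) (it falls / it rises / no change)

- a doubled species enters its step squared and goes two at a time
- solid, in amounts per volume of the solution: solid electrophile
- at the start none of the solid electrophile is in solution
- what has only dissolved of solid electrophile counts as not reacted
- run time (eta): 1.0 min

**Crossover level.** The solid feeds the solution faster than coupling drains it, since the dissolving coefficient 0.93 s⁻¹ exceeds the coupling's 0.118 s⁻¹ at the gamma charge. So I hold the electrophile at its solubility, 41 mM. Coupling is then pseudo-first-order in nucleophile, with constant 0.0152 s⁻¹. The dimer path and the coupling take nucleophile equally fast at 0.0361 M, which I call the crossover level. Eta charges 4.43 times this level and gamma 8.86 times.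

**Kind extreme.** Suppose the acid costs no nucleophile. One nucleophile then goes per coupling. Integrating that together with the dimer path gives product equal to the crossover level times the logarithm of one plus the charge over that level times 0.598, the share of nucleophile that coupling by itself would use in the run time. That reacts 29.2% in eta and 41.5% in gamma.

**Harsh extreme.** Suppose instead that each coupling also loses one nucleophile to its acid. Integrating with two nucleophile per coupling gives 23.7% in eta and 35.0% in gamma.

**My commitment.** The binding constant times the eta charge is 14.1, so acid is bound readily at first, and I stand near the harsh end. Its gap of 11 percentage points says the answer rises. The forecast gives 25% (23% to 27%) and 35% (32% to 38%), also it rises: “Doubling the nucleophile helps less than proportionally because dimerisation is second order.”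

**The flask.** Eta reaches 24.2% and gamma 34.0%. From the lower nucleophile charge to the higher, the part reacted behaves so: it rises, by 9.8 points, and this gap between the flasks comes from the difference in nucleophile charge. The crossover level holds both brakes: gamma gives 82.7% without the dimer path and 67.0% with the solubility raised, and the dissolving with it. In gamma, a solid charge of 0.139 M or 0.188 M moves the answer by 5 points, past the forecast's range. The solid charge stands nowhere in the crossover level, so for the neighbour with 0.40 M of solid I scale eta's harsh figure to 9.48%, and that flask gives 9.68%.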